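**Plan**

1. Retrosynthetic cuts: the four masked hydroxyl groups are freed last. Flavone 1 is opened at O1–C2 (ynone closure), then at O1–C8a and C4a–C4 in one stroke (aryne plus arylpropiolic acid). The acid is cut at the ring B–alkyne bond, flavone 2 at O1–C2/C2–C3 (chalcone) and C4–C4a (acetylation), and finally the ring B–C8 biaryl bond.
2. Enabling feature: in flavone 1 the adjacent ring A carbons C8a and C4a carry O1 and the C4 carbonyl, and C5 next to C4a carries oxygen. A 3-alkoxybenzyne takes up exactly this oxygen/acyl pair from a carboxylic acid, the alkoxy group steering the acyl group to its own side.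
3. Forward order: ring A of flavone 2 (a mirror-symmetric resorcinol) is joined to ring B, and ring C of flavone 2 is built on it. The propiolic acid is then attached to ring B, ring A of flavone 1 arrives as 3,5-dimethoxybenzyne, ring C of flavone 1 closes, and BCl3 unmasks the phenols.
4. Stereochemistry: the target has no stereocentre and its biaryl axis carries no descriptor, so nothing has to be set. The E-alkene of chalcone 13 is consumed in the following step.

Key step: step 12

Remark on the chemistry: flavone 1 is the 5-hydroxy-7-methoxychromone unit, flavone 2 the 8-arylchromone unit, and ring B the phenol ring between them. It is assumed that any ynone that closes to the flavone during step 12 is simply carried into step 13.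

**Route**

Step 1
Reactants: 1 5-methoxyresorcinol
Product: 2 1-methoxy-3,5-bis(methoxymethoxy)benzene
Conditions: MOMCl, i-Pr2NEt, CH2Cl2, 0 °C to rt
Reagents that add atoms: chloromethyl methyl ether, SMILES COCCl
Why: Williamson-type O-alkylation of both phenols should give the bis-MOM ether, whose two acetal groups later direct lithiation to the carbon between them.

Step 2
Reactants: 3 4-bromo-2-iodophenol
Product: 4 1-(benzyloxy)-4-bromo-2-iodobenzene
Conditions: BnBr, K2CO3, acetone, reflux
Reagents that add atoms: benzyl bromide, SMILES BrCc1ccccc1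
Why: Williamson ether synthesis should mask the ring B phenol as a benzyl ether that lasts until BCl3 removes it in the final step.

Step 3
Reactants: 2 1-methoxy-3,5-bis(methoxymethoxy)benzene; 4 1-(benzyloxy)-4-bromo-2-iodobenzene
Product: 7 2'-(benzyloxy)-5'-bromo-4-methoxy-2,6-bis(methoxymethoxy)-1,1'-biphenyl, via aryllithium 5 (not isolated), via arylzinc chloride 6 (not isolated)
Conditions: n-BuLi, THF, 0 °C; ZnCl2, 0 °C to rt; then 4, Pd(PPh3)4 (5 mol %), 60 °C
Reagents that add atoms: none
Why: Directed ortho-metalation between the two MOM ethers, transmetalation to zinc and Negishi coupling should give the biaryl, because zerovalent palladium inserts into the C–I bond of 4 much faster than into its C–Br bond, which is kept for step 9.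

Step 4
Reactants: 7 2'-(benzyloxy)-5'-bromo-4-methoxy-2,6-bis(methoxymethoxy)-1,1'-biphenyl
Product: 8 2'-(benzyloxy)-5'-bromo-4-methoxy-[1,1'-biphenyl]-2,6-diol
Conditions: 3 M aq. HCl, MeOH, 55 °C
Reagents that add atoms: none
Why: Acid-catalysed acetal cleavage in methanol should remove both MOM groups, leave the benzyl ether, and expose a resorcinol whose two free ring positions are equivalent by symmetry.

Step 5
Reactants: 8 2'-(benzyloxy)-5'-bromo-4-methoxy-[1,1'-biphenyl]-2,6-diol
Product: 10 1-[2'-(benzyloxy)-5'-bromo-2,6-dihydroxy-4-methoxy-[1,1'-biphenyl]-3-yl]ethan-1-one, via ketiminium chloride 9 (not isolated)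
Conditions: MeCN, ZnCl2, HCl (g), Et2O, 0 °C; then H2O, 90 °C
Reagents that add atoms: acetonitrile, SMILES CC#N; water, SMILES O
Why: Houben–Hoesch acylation of the phloroglucinol-type ring should place the acetyl group on the only kind of free position (between hydroxyl and methoxy) and hydrolysis of the ketiminium salt gives the methyl ketone, the benzyl aryl ether being stable to ethereal HCl at 0 °C.

Step 6
Reactants: 10 1-[2'-(benzyloxy)-5'-bromo-2,6-dihydroxy-4-methoxy-[1,1'-biphenyl]-3-yl]ethan-1-one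
Product: 11 1-[2',6-bis(benzyloxy)-5'-bromo-2-hydroxy-4-methoxy-[1,1'-biphenyl]-3-yl]ethan-1-one
Conditions: BnBr (1.05 equiv), K2CO3, acetone, 50 °C
Reagents that add atoms: benzyl bromide, SMILES BrCc1ccccc1
Why: Selective Williamson benzylation should occur at the hydroxyl para to the acetyl group, because the ortho hydroxyl is tied up in a hydrogen bond to the carbonyl and is far less nucleophilic.

Step 7
Reactants: 11 1-[2',6-bis(benzyloxy)-5'-bromo-2-hydroxy-4-methoxy-[1,1'-biphenyl]-3-yl]ethan-1-one; 12 4-methoxybenzaldehyde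
Product: 13 (E)-1-[2',6-bis(benzyloxy)-5'-bromo-2-hydroxy-4-methoxy-[1,1'-biphenyl]-3-yl]-3-(4-methoxyphenyl)prop-2-en-1-one
Conditions: KOH (50 % aq.), EtOH, rt
Reagents that add atoms: none
Why: Claisen–Schmidt aldol condensation should give the 2'-hydroxychalcone, the E-alkene arising from E1cB dehydration of the aldol.

Step 8
Reactants: 13 (E)-1-[2',6-bis(benzyloxy)-5'-bromo-2-hydroxy-4-methoxy-[1,1'-biphenyl]-3-yl]-3-(4-methoxyphenyl)prop-2-en-1-one
Product: 14 7-(benzyloxy)-8-[2-(benzyloxy)-5-bromophenyl]-5-methoxy-2-(4-methoxyphenyl)-4H-chromen-4-one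
Conditions: I2 (10 mol %), DMSO, 130 °C
Reagents that add atoms: none
Why: Iodine-catalysed oxidative cyclisation of a 2'-hydroxychalcone in DMSO should close ring C of flavone 2 through the only free phenol, which places the aryl group at C8 without any C6/C8 ambiguity.

Step 9
Reactants: 14 7-(benzyloxy)-8-[2-(benzyloxy)-5-bromophenyl]-5-methoxy-2-(4-methoxyphenyl)-4H-chromen-4-one; 15 propiolic acid
Product: 16 3-{4-(benzyloxy)-3-[7-(benzyloxy)-5-methoxy-2-(4-methoxyphenyl)-4-oxo-4H-chromen-8-yl]phenyl}prop-2-ynoic acid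
Conditions: Pd2(dba)3 (2.5 mol %), 2-dicyclohexylphosphino-2',4',6'-triisopropylbiphenyl (10 mol %), DBU, DMSO, 50 °C; then 1 M HCl
Reagents that add atoms: none
Why: Copper-free Sonogashira coupling of the aryl bromide with propiolic acid as its amidinium salt should give the arylpropiolic acid, the low temperature being chosen so that the carboxyl group is retained.

Step 10
Reactants: 17 3,5-dimethoxyphenol
Product: 18 2-bromo-3,5-dimethoxyphenol
Conditions: NBS (1.0 equiv), CH2Cl2, −78 °C to rt
Reagents that add atoms: N-bromosuccinimide, SMILES O=C1CCC(=O)N1Br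
Why: Electrophilic aromatic bromination with NBS in a non-polar solvent at low temperature should go ortho to the free hydroxyl group rather than to the more crowded carbon between the two methoxy groups.

Step 11
Reactants: 18 2-bromo-3,5-dimethoxyphenol
Product: 22 3,5-dimethoxy-2-(trimethylsilyl)phenyl trifluoromethanesulfonate, via silyl ether 19 (not isolated), via aryllithium 20 (not isolated), via lithium phenolate 21 (not isolated)
Conditions: HMDS, THF, 70 °C, evaporate; n-BuLi, THF, −100 °C; Tf2O, −100 °C to rt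
Reagents that add atoms: hexamethyldisilazane, SMILES C[Si](C)(C)N[Si](C)(C)C; trifluoromethanesulfonic anhydride, SMILES O=S(=O)(OS(=O)(=O)C(F)(F)F)C(F)(F)F
Why: O-silylation, bromine–lithium exchange, retro-Brook 1,3-shift of silicon from oxygen to carbon and triflation of the phenolate form the standard sequence to ortho-silylaryl triflates and should fix silicon next to the methoxy group.

Step 12
Reactants: 16 3-{4-(benzyloxy)-3-[7-(benzyloxy)-5-methoxy-2-(4-methoxyphenyl)-4-oxo-4H-chromen-8-yl]phenyl}prop-2-ynoic acid; 22 3,5-dimethoxy-2-(trimethylsilyl)phenyl trifluoromethanesulfonate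
Product: 25 3-{4-(benzyloxy)-3-[7-(benzyloxy)-5-methoxy-2-(4-methoxyphenyl)-4-oxo-4H-chromen-8-yl]phenyl}-1-(2-hydroxy-4,6-dimethoxyphenyl)prop-2-yn-1-one, via cesium carboxylate 23 (not isolated), via 3,5-dimethoxybenzyne 24 (not isolated)
Conditions: 22 (1.5 equiv), CsF (4 equiv), THF, 125 °C, sealed tube; aq. NH4Cl
Reagents that add atoms: none
Why: CsF turns 16 into the cesium propiolate 23 and strips silicon from 22, and loss of triflate releases 3,5-dimethoxybenzyne 24. The carboxylate oxygen adds to the aryne carbon remote from the flanking methoxy group, and the aryl anion formed beside that methoxy group attacks the ester carbonyl through a four-membered ring that opens to the ketone and the phenoxide of 25. This is the known fluoride-induced insertion of arynes into the acyl–oxygen bond of carboxylic acids to give ortho-hydroxyaryl ketones, here with an arylpropiolic acid. No ring closes and no stereocentre forms; the step makes O1–C8a and C4a–C4 of flavone 1. Regioselectivity on the unsymmetrical aryne is required and should come from the inductively withdrawing methoxy group next to the triple bond, which sends the nucleophile to the distal carbon, while the absence of any other acidic hydrogen in 16 and the aprotic medium keep the aryl anion from being protonated before acyl transfer. Any phenoxide that already adds to the alkyne in the flask in the 6-endo sense is the product of step 13 and is carried on with the rest.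

Step 13
Reactants: 25 3-{4-(benzyloxy)-3-[7-(benzyloxy)-5-methoxy-2-(4-methoxyphenyl)-4-oxo-4H-chromen-8-yl]phenyl}-1-(2-hydroxy-4,6-dimethoxyphenyl)prop-2-yn-1-one
Product: 27 7-(benzyloxy)-8-[2-(benzyloxy)-5-(5,7-dimethoxy-4-oxo-4H-chromen-2-yl)phenyl]-5-methoxy-2-(4-methoxyphenyl)-4H-chromen-4-one, via enaminone 26 (not isolated)
Conditions: Et2NH (excess), EtOH–THF, 60 °C
Reagents that add atoms: none
Why: Conjugate addition of diethylamine to the ynone should give enaminone 26, and the phenol then displaces the amine by 6-endo addition–elimination (oxa-Michael), which closes ring C of flavone 1 and avoids the 5-exo path to an aurone.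

Step 14
Reactants: 27 7-(benzyloxy)-8-[2-(benzyloxy)-5-(5,7-dimethoxy-4-oxo-4H-chromen-2-yl)phenyl]-5-methoxy-2-(4-methoxyphenyl)-4H-chromen-4-one
Product: 29 putraflavone, via dichloroboryl ether 28 (not isolated)
Conditions: BCl3 (1 M in CH2Cl2, excess), pentamethylbenzene, CH2Cl2, −78 °C to rt; then MeOH, H2O
Reagents that add atoms: none
Why: Lewis acid ether cleavage with BCl3 should remove both benzyl ethers (the benzyl cation is trapped by pentamethylbenzene) and, through chelation to the two C4 carbonyls, both C5 methyl ethers, while the non-chelated 7-methoxy group of flavone 1 and the anisyl methoxy group stay.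

**Compound list**

1 | 5-methoxyresorcinol | COc1cc(O)cc(O)c1 | starting material
2 | 1-methoxy-3,5-bis(methoxymethoxy)benzene | COCOc1cc(OC)cc(OCOC)c1 | intermediate
3 | 4-bromo-2-iodophenol | Oc1ccc(Br)cc1I | starting material
4 | 1-(benzyloxy)-4-bromo-2-iodobenzene | Brc1ccc(OCc2ccccc2)c(I)c1 | intermediate
5 | [4-methoxy-2,6-bis(methoxymethoxy)phenyl]lithium | [Li]c1c(OCOC)cc(OC)cc1OCOC | intermediate
6 | chloro[4-methoxy-2,6-bis(methoxymethoxy)phenyl]zinc | Cl[Zn]c1c(OCOC)cc(OC)cc1OCOC | intermediate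
7 | 2'-(benzyloxy)-5'-bromo-4-methoxy-2,6-bis(methoxymethoxy)-1,1'-biphenyl | COCOc1cc(OC)cc(OCOC)c1-c1cc(Br)ccc1OCc1ccccc1 | intermediate
8 | 2'-(benzyloxy)-5'-bromo-4-methoxy-[1,1'-biphenyl]-2,6-diol | COc1cc(O)c(-c2cc(Br)ccc2OCc2ccccc2)c(O)c1 | intermediate
9 | 1-[2'-(benzyloxy)-5'-bromo-2,6-dihydroxy-4-methoxy-[1,1'-biphenyl]-3-yl]ethan-1-iminium chloride | CC(=[NH2+])c1c(OC)cc(O)c(-c2cc(Br)ccc2OCc2ccccc2)c1O.[Cl-] | intermediate
10 | 1-[2'-(benzyloxy)-5'-bromo-2,6-dihydroxy-4-methoxy-[1,1'-biphenyl]-3-yl]ethan-1-one | CC(=O)c1c(OC)cc(O)c(-c2cc(Br)ccc2OCc2ccccc2)c1O | intermediate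
11 | 1-[2',6-bis(benzyloxy)-5'-bromo-2-hydroxy-4-methoxy-[1,1'-biphenyl]-3-yl]ethan-1-one | CC(=O)c1c(OC)cc(OCc2ccccc2)c(-c2cc(Br)ccc2OCc2ccccc2)c1O | intermediate
12 | 4-methoxybenzaldehyde | COc1ccc(C=O)cc1 | starting material
13 | (E)-1-[2',6-bis(benzyloxy)-5'-bromo-2-hydroxy-4-methoxy-[1,1'-biphenyl]-3-yl]-3-(4-methoxyphenyl)prop-2-en-1-one | COc1ccc(/C=C/C(=O)c2c(OC)cc(OCc3ccccc3)c(-c3cc(Br)ccc3OCc3ccccc3)c2O)cc1 | intermediate
14 | 7-(benzyloxy)-8-[2-(benzyloxy)-5-bromophenyl]-5-methoxy-2-(4-methoxyphenyl)-4H-chromen-4-one | COc1ccc(-c2cc(=O)c3c(OC)cc(OCc4ccccc4)c(-c4cc(Br)ccc4OCc4ccccc4)c3o2)cc1 | intermediate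
15 | propiolic acid | C#CC(=O)O | starting material
16 | 3-{4-(benzyloxy)-3-[7-(benzyloxy)-5-methoxy-2-(4-methoxyphenyl)-4-oxo-4H-chromen-8-yl]phenyl}prop-2-ynoic acid | OC(=O)C#Cc1ccc(OCc2ccccc2)c(-c2c(OCc3ccccc3)cc(OC)c3c(=O)cc(-c4ccc(OC)cc4)oc23)c1 | intermediate
17 | 3,5-dimethoxyphenol | COc1cc(O)cc(OC)c1 | starting material
18 | 2-bromo-3,5-dimethoxyphenol | COc1cc(O)c(Br)c(OC)c1 | intermediate
19 | (2-bromo-3,5-dimethoxyphenoxy)trimethylsilane | COc1cc(O[Si](C)(C)C)c(Br)c(OC)c1 | intermediate
20 | [2,4-dimethoxy-6-(trimethylsilyloxy)phenyl]lithium | COc1cc(O[Si](C)(C)C)c([Li])c(OC)c1 | intermediate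
21 | lithium 3,5-dimethoxy-2-(trimethylsilyl)phenolate | COc1cc([O-])c([Si](C)(C)C)c(OC)c1.[Li+] | intermediate
22 | 3,5-dimethoxy-2-(trimethylsilyl)phenyl trifluoromethanesulfonate | COc1cc(OC)c([Si](C)(C)C)c(OS(=O)(=O)C(F)(F)F)c1 | intermediate
23 | cesium 3-{4-(benzyloxy)-3-[7-(benzyloxy)-5-methoxy-2-(4-methoxyphenyl)-4-oxo-4H-chromen-8-yl]phenyl}prop-2-ynoate | [Cs+].[O-]C(=O)C#Cc1ccc(OCc2ccccc2)c(-c2c(OCc3ccccc3)cc(OC)c3c(=O)cc(-c4ccc(OC)cc4)oc23)c1 | intermediate
24 | 3,5-dimethoxybenzyne (1,2-didehydro-3,5-dimethoxybenzene) | COC1=CC(OC)=CC#C1 | intermediate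
25 | 3-{4-(benzyloxy)-3-[7-(benzyloxy)-5-methoxy-2-(4-methoxyphenyl)-4-oxo-4H-chromen-8-yl]phenyl}-1-(2-hydroxy-4,6-dimethoxyphenyl)prop-2-yn-1-one | COc1cc(O)c(C(=O)C#Cc2ccc(OCc3ccccc3)c(-c3c(OCc4ccccc4)cc(OC)c4c(=O)cc(-c5ccc(OC)cc5)oc34)c2)c(OC)c1 | intermediate
26 | (E)-3-{4-(benzyloxy)-3-[7-(benzyloxy)-5-methoxy-2-(4-methoxyphenyl)-4-oxo-4H-chromen-8-yl]phenyl}-3-(diethylamino)-1-(2-hydroxy-4,6-dimethoxyphenyl)prop-2-en-1-one | CCN(CC)/C(=C/C(=O)c1c(O)cc(OC)cc1OC)c1ccc(OCc2ccccc2)c(-c2c(OCc3ccccc3)cc(OC)c3c(=O)cc(-c4ccc(OC)cc4)oc23)c1 | intermediate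
27 | 7-(benzyloxy)-8-[2-(benzyloxy)-5-(5,7-dimethoxy-4-oxo-4H-chromen-2-yl)phenyl]-5-methoxy-2-(4-methoxyphenyl)-4H-chromen-4-one | COc1ccc(-c2cc(=O)c3c(OC)cc(OCc4ccccc4)c(-c4cc(-c5cc(=O)c6c(OC)cc(OC)cc6o5)ccc4OCc4ccccc4)c3o2)cc1 | intermediate
28 | tetrakis(O-dichloroboryl) ether of putraflavone | COc1ccc(-c2cc(=O)c3c(OB(Cl)Cl)cc(OB(Cl)Cl)c(-c4cc(-c5cc(=O)c6c(OB(Cl)Cl)cc(OC)cc6o5)ccc4OB(Cl)Cl)c3o2)cc1 | intermediate
29 | putraflavone, 5,7-dihydroxy-8-[2-hydroxy-5-(5-hydroxy-7-methoxy-4-oxo-4H-chromen-2-yl)phenyl]-2-(4-methoxyphenyl)-4H-chromen-4-one | COc1ccc(-c2cc(=O)c3c(O)cc(O)c(-c4cc(-c5cc(=O)c6c(O)cc(OC)cc6o5)ccc4O)c3o2)cc1 | target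

**Step count and risks**

Total steps: 14. Longest linear sequence: 11 steps (steps 1, 3, 4, 5, 6, 7, 8, 9, 12, 13, 14).

Risk 1, step 12 (aryne insertion). The cesium arylpropiolate may lose CO2 at 125 °C before it meets the aryne. The aryl anion may be protonated before the acyl shift, leaving an aryl ester. The product phenoxide may be arylated by excess aryne or may close onto the alkyne in an uncontrolled sense. The fallback drops the aryne and builds flavone 1 by the chalcone route.
- It sets out from bromide 14, which is formylated by reductive carbonylation (Pd(OAc)2, di(1-adamantyl)-n-butylphosphine, CO/H2, TMEDA, toluene, 100 °C) to 4-(benzyloxy)-3-[7-(benzyloxy)-5-methoxy-2-(4-methoxyphenyl)-4-oxo-4H-chromen-8-yl]benzaldehyde F1.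
- Claisen–Schmidt condensation of F1 with commercial 1-(2-hydroxy-4,6-dimethoxyphenyl)ethanone (KOH, EtOH–THF, rt) should give the chalcone (E)-3-{4-(benzyloxy)-3-[7-(benzyloxy)-5-methoxy-2-(4-methoxyphenyl)-4-oxo-4H-chromen-8-yl]phenyl}-1-(2-hydroxy-4,6-dimethoxyphenyl)prop-2-en-1-one F2.
- Oxidative cyclisation of F2 with catalytic I2 in DMSO at 130 °C rejoins the route at 27.

Risk 2, step 9 (coupling with propiolic acid). Oxidative addition into the electron-rich C–Br bond may be slow, and while it lags the propiolate may lose CO2, leading to the terminal alkyne and on to a symmetrical diarylalkyne. The fallback installs the carboxyl group last.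
- It sets out from bromide 14, which undergoes Sonogashira coupling with ethynyltrimethylsilane (PdCl2(PPh3)2, CuI, Et3N, THF, 70 °C) to give 7-(benzyloxy)-8-{2-(benzyloxy)-5-[(trimethylsilyl)ethynyl]phenyl}-5-methoxy-2-(4-methoxyphenyl)-4H-chromen-4-one F3.
- Desilylation (K2CO3, MeOH–THF, rt) gives the terminal alkyne 7-(benzyloxy)-8-[2-(benzyloxy)-5-ethynylphenyl]-5-methoxy-2-(4-methoxyphenyl)-4H-chromen-4-one F4.
- Carboxylation of F4 with CO2 (1 atm, Cs2CO3, AgI 5 mol %, DMF, 50 °C, then 1 M HCl) returns to the route at acid 16.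

Risk 3, step 3 (lithiation and Negishi coupling). Lithiation may be incomplete or may stray to the position between methoxy and MOM-oxy. Coupling to the tri-ortho-substituted biaryl may be sluggish, and at longer reaction times the iodide-over-bromide selectivity may erode. The fallback reverses the polarity of the partners and uses a Suzuki–Miyaura coupling.
- It sets out from 2, which is lithiated (n-BuLi, THF, 0 °C) and quenched with I2 to give 2-iodo-5-methoxy-1,3-bis(methoxymethoxy)benzene F5, an isolable compound on which the site of metalation can be checked.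
- It also sets out from 4, which is converted by iodine–magnesium exchange (i-PrMgCl·LiCl, THF, −20 °C), B(OMe)3 and aqueous acid into [2-(benzyloxy)-5-bromophenyl]boronic acid F6.
- Coupling of F5 with F6 (Pd(PPh3)4, K3PO4, DME–H2O, 80 °C) comes back to the route at biaryl 7.

**Further compounds**

F1 | step 12 | 4-(benzyloxy)-3-[7-(benzyloxy)-5-methoxy-2-(4-methoxyphenyl)-4-oxo-4H-chromen-8-yl]benzaldehyde | O=Cc1ccc(OCc2ccccc2)c(-c2c(OCc3ccccc3)cc(OC)c3c(=O)cc(-c4ccc(OC)cc4)oc23)c1
F2 | step 12 | (E)-3-{4-(benzyloxy)-3-[7-(benzyloxy)-5-methoxy-2-(4-methoxyphenyl)-4-oxo-4H-chromen-8-yl]phenyl}-1-(2-hydroxy-4,6-dimethoxyphenyl)prop-2-en-1-one | COc1cc(O)c(C(=O)/C=C/c2ccc(OCc3ccccc3)c(-c3c(OCc4ccccc4)cc(OC)c4c(=O)cc(-c5ccc(OC)cc5)oc34)c2)c(OC)c1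
F3 | step 9 | 7-(benzyloxy)-8-{2-(benzyloxy)-5-[(trimethylsilyl)ethynyl]phenyl}-5-methoxy-2-(4-methoxyphenyl)-4H-chromen-4-one | C[Si](C)(C)C#Cc1ccc(OCc2ccccc2)c(-c2c(OCc3ccccc3)cc(OC)c3c(=O)cc(-c4ccc(OC)cc4)oc23)c1
F4 | step 9 | 7-(benzyloxy)-8-[2-(benzyloxy)-5-ethynylphenyl]-5-methoxy-2-(4-methoxyphenyl)-4H-chromen-4-one | C#Cc1ccc(OCc2ccccc2)c(-c2c(OCc3ccccc3)cc(OC)c3c(=O)cc(-c4ccc(OC)cc4)oc23)c1
F5 | step 3 | 2-iodo-5-methoxy-1,3-bis(methoxymethoxy)benzene | COCOc1cc(OC)cc(OCOC)c1I
F6 | step 3 | [2-(benzyloxy)-5-bromophenyl]boronic acid | OB(O)c1cc(Br)ccc1OCc1ccccc1
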